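The constants used here were chosen freely, and the outcome is calculated.

Counted by the substrate in it, what the six species hold in a closed flask stays equal to the charge, so the question is how that charge divides.

all flasks: substrate 0.050 M
- eta: time 25 d; a closed flask charged with all of it at once and left for 25 d
- gamma: one stirred flow tank at steady state, fed with the mixture as stated, mean residence time 25 d

    substrate → single ring (k1 = 0.38 h⁻¹)
    2 substrate → open dimer (k2 = 20 M⁻¹ h⁻¹)
    substrate + open dimer → open trimer (k3 = 2.4 M⁻¹ h⁻¹)
    open dimer → ring dimer (k4 = 0.026 h⁻¹)
    substrate + single ring ⇌ idle adduct, settled at all times (K5 = 33 M⁻¹)

- a species is counted by the substrate in it: one open dimer or ring dimer or idle adduct counts as two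
- a species is counted by the substrate in it: one open trimer counts as three
- amounts and yields of single ring count idle adduct too
- where a step has two of a species, its rate is k times that concentration squared, and two are used at each turn
- the stated concentrations are those of everything mixed, before any reaction; amounts are the same in each set-up
- in an amount of single ring, one idle adduct counts as one single ring
- run time (eta): 25 d

1. the set-up with the highest amount of single ring at the outlet or at the end, in percent of the substrate put in ("none" if the first two lie within 2 percentage points) (eta / gamma / none)
2. amount of single ring at the outlet or at the end, in percent of the substrate put in, eta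
3. amount of single ring at the outlet or at the end, in percent of the substrate put in, gamma

*What divides the substrate?* Let s be free substrate, a the ring constant 0.38 h⁻¹, and b the dimer constant 20 M⁻¹ h⁻¹. Substrate goes to single ring at a·s and to open dimer at 2b·s·s. The crossover concentration s* = a/(2b), the free substrate at which the two steps use it equally fast, is 0.00950 M. The ratio s*/s is the selectivity factor for single ring.

*Where does eta stand?* Let c be the charge. In eta, c is 5.26 times s*, so the selectivity factor starts at 0.190.

*Does the time enter?* I take it not: in eta the half-life of substrate by the ring step alone is 0.076 d, shorter than the run, so I integrate down to empty. Each single ring costs 1 + s/s* substrates, which gives a yield of (s*/c)·ln(1 + c/s*). For eta that is 34.9 %.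

*The weak spot?* In both reckonings I dropped the idle adduct and the open trimer. While s stands near the charge in eta, the adduct constant times s is 1.6, so idle adduct outweighs free single ring. The adduct holds s down, which raises my eta figure, while the substrate taken into open trimer lowers it. I judge the adduct the stronger of the two, so I read my eta figure as somewhat low.

*And gamma?* Feed equals washout plus the two steps, a quadratic in s with residence time 25 d. It gives 2.14 × 10⁻⁴ M, far below s*, and a yield of 97.4 %. My choice is gamma.

*The forecast?* It reasoned that “low free substrate favours the ring” and chose gamma. It gave 36.5 % for eta (range 35 % to 38 %) and 96.9 % for gamma (range 96.3 % to 97.4 %). Mine is lower on eta and higher on gamma.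

The simulation gives gamma, with 36.3 % single ring in eta and 96.7 % in gamma. Substrate in the gamma tank stands at 2.12 × 10⁻⁴ M, which puts the selectivity factor there at 44.8. The neighbour of eta charged with 0.013 M starts at 1.37 times s*, and the same integral gives it 63.0 %. That neighbour ends with 64.2 % single ring against 34.0 % ring dimer.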